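**Plan**

- Retrosynthesis: the three benzyl ethers come off last. The pyranone ring of the apigenin unit is cut at O1–C2 and C2–C3 (aryl ester, then O-to-C acyl shift), which leaves benzoic acid 13 and acetophenone 14. The 7-O–CH3 bond is cut next, and ring A of the methoxyflavone unit is cut at C7–C8 and C5–C6 into pyranone 6 and aryloxyacetate 9.
- Enabling feature: in ring A of the 7-methoxyflavone unit, C6 carries the diaryl ether oxygen and sits between C5 and C7, which both bear oxygen and can both start as ester carbonyl carbons. C6 and its oxygen therefore arrive together as the OCH2 group of an aryloxyacetate made by O-alkylation of an unhindered phenol, so the crowded ether is never made by a coupling.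
- Forward order: pyranone ring C carrying ring B (steps 1–3), then ring A by Claisen–Dieckmann annulation onto the pyranone (step 5), then 7-O-methylation and ester unmasking, then the pyranone ring of the apigenin unit onto its preformed ring A (steps 8–9), then hydrogenolysis.
- Stereochemistry: the target has no stereocentre and no stereogenic double bond, so none has to be set.

Key step: step 5

Assumption: acetophenone 14 is taken as a purchasable compound, and the hydrogen-bonded 5-OH of the methoxyflavone unit is carried unprotected from step 5 onwards.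

**Route**

Step 1
Reactants: 1 1-(benzyloxy)-4-ethynylbenzene
Product: 2 3-[4-(benzyloxy)phenyl]prop-2-ynoic acid
Conditions: n-BuLi, THF, −78 °C; CO2, −78 °C to rt; aq. HCl
Reagents that add atoms: carbon dioxide, O=C=O
Why: Deprotonation of the terminal alkyne and trapping of the lithium acetylide with CO2 (acetylide carboxylation) is the standard entry to arylpropiolic acids and leaves the benzyl ether untouched.

Step 2
Reactants: 2 3-[4-(benzyloxy)phenyl]prop-2-ynoic acid
Product: 3 3-[4-(benzyloxy)phenyl]prop-2-ynoyl chloride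
Conditions: (COCl)2, DMF (cat.), CH2Cl2, 0 °C to rt; evaporate, use crude
Reagents that add atoms: oxalyl chloride, O=C(Cl)C(=O)Cl
Why: Acid chloride formation with oxalyl chloride under DMF catalysis (Vilsmeier-type activation) proceeds at or below room temperature, where addition of HCl to the conjugated alkyne should stay slow.

Step 3
Reactants: 3 3-[4-(benzyloxy)phenyl]prop-2-ynoyl chloride; 4 methyl acetoacetate
Product: 6 methyl 6-[4-(benzyloxy)phenyl]-2-methyl-4-oxo-4H-pyran-3-carboxylate, via alkynoyl acetoacetate 5 (not isolated)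
Conditions: MgCl2, pyridine, CH2Cl2, 0 °C to rt; then DMAP (0.2 equiv), rt
Reagents that add atoms: none
Why: Soft enolisation of the β-keto ester as its magnesium chelate directs the ynoyl chloride to carbon (C-acylation), and the acetyl enol oxygen of 5 then adds to the ynone β-carbon in a 6-endo-dig oxa-Michael closure, steered to the six-membered ring by DMAP addition–elimination, which is the established arylpropioloyl chloride route to 6-aryl-2-methyl-4-pyranone-3-carboxylates.

Step 4
Reactants: 7 tert-butyl 4-hydroxybenzoate; 8 methyl bromoacetate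
Product: 9 methyl 2-[4-(tert-butoxycarbonyl)phenoxy]acetate
Conditions: K2CO3, acetone, reflux
Reagents that add atoms: none
Why: Williamson ether synthesis: the unhindered phenoxide displaces bromide from the primary α-bromo ester (SN2) and the tert-butyl ester is inert to K2CO3.

Step 5
Reactants: 6 methyl 6-[4-(benzyloxy)phenyl]-2-methyl-4-oxo-4H-pyran-3-carboxylate; 9 methyl 2-[4-(tert-butoxycarbonyl)phenoxy]acetate
Product: 11 tert-butyl 4-({2-[4-(benzyloxy)phenyl]-5,7-dihydroxy-4-oxo-4H-chromen-6-yl}oxy)benzoate, via aryloxymethyl ketone 10 (not isolated)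
Conditions: LiN(iPr)2 (1.1 equiv), THF, −78 °C; 9, −78 to −40 °C; LiN(iPr)2 (2.4 equiv), −78 to 0 °C; AcOH
Reagents that add atoms: none
Why: Proposed new method: LiN(iPr)2 removes a proton from the 2-methyl group of 6 (vinylogous to both the C4 ketone and the C3 ester), the dienolate carbon (future C8) is acylated by the aryloxyacetate (C7–C8, Claisen) to give ketone 10 as its enolate, and further base forms the dianion whose aryloxy-bearing carbon (C6) attacks the neighbouring pyranone ester carbon (C5–C6, Dieckmann), after which loss of methoxide and enolisation give the resorcinol ring. The closest known reaction type is the tandem Claisen–Dieckmann annulation of laterally lithiated ortho-toluates or homophthalates with esters to 1,3-dihydroxynaphthalenes, together with the lateral acylation of 2-methyl-4-pyranones. Ring A closes in a 6-exo-trig mode, the enolate carbon adding to the exocyclic ester carbonyl. No stereocentre is formed. The closure has to go through C6 and not through the more acidic C8, the enolate oxygen or the ring carbonyl C4: C8 could only form a four-membered ring, C4 only a bridged aldol adduct, O-acylation to the enol lactone is reversed by methoxide while C-acylation is made irreversible by aromatisation, and in the dianion the last-formed carbanion C6 is the most nucleophilic site. The lateral anion must also choose between two esters, and here the inductively activated, unhindered aryloxyacetate should win over the bulky tert-butyl benzoate, which is further deactivated by its para oxygen.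

Step 6
Reactants: 11 tert-butyl 4-({2-[4-(benzyloxy)phenyl]-5,7-dihydroxy-4-oxo-4H-chromen-6-yl}oxy)benzoate
Product: 12 tert-butyl 4-({2-[4-(benzyloxy)phenyl]-5-hydroxy-7-methoxy-4-oxo-4H-chromen-6-yl}oxy)benzoate
Conditions: MeI (1.1 equiv), K2CO3 (1.2 equiv), acetone, rt
Reagents that add atoms: iodomethane, CI
Why: Williamson O-methylation under weak base takes place at the acidic, free 7-OH (vinylogous to the C4 carbonyl), whereas the 5-OH is held in a hydrogen bond to C4=O and flanked by the aryloxy group, the usual basis of selective 7-O-alkylation of 5,7-dihydroxyflavones.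

Step 7
Reactants: 12 tert-butyl 4-({2-[4-(benzyloxy)phenyl]-5-hydroxy-7-methoxy-4-oxo-4H-chromen-6-yl}oxy)benzoate
Product: 13 4-({2-[4-(benzyloxy)phenyl]-5-hydroxy-7-methoxy-4-oxo-4H-chromen-6-yl}oxy)benzoic acid
Conditions: TFA, CH2Cl2, 0 °C to rt
Reagents that add atoms: none
Why: Acidolysis of the tert-butyl ester (loss of the tert-butyl cation as 2-methylpropene) is fast in TFA at room temperature, conditions that the aryl benzyl ether, the aryl methyl ether and the diaryl ether should tolerate.

Step 8
Reactants: 13 4-({2-[4-(benzyloxy)phenyl]-5-hydroxy-7-methoxy-4-oxo-4H-chromen-6-yl}oxy)benzoic acid; 14 1-[2,4-bis(benzyloxy)-6-hydroxyphenyl]ethan-1-one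
Product: 15 2-acetyl-3,5-bis(benzyloxy)phenyl 4-({2-[4-(benzyloxy)phenyl]-5-hydroxy-7-methoxy-4-oxo-4H-chromen-6-yl}oxy)benzoate
Conditions: DCC, DMAP (cat.), 14 (1.5 equiv), CH2Cl2, 0 °C to rt
Reagents that add atoms: none
Why: Steglich esterification via the acylpyridinium ion should acylate the phenol of 14 (used in excess), while the 5-OH of 13, hydrogen-bonded to the pyranone carbonyl and substituted on both ortho positions, should stay out of the reaction.

Step 9
Reactants: 15 2-acetyl-3,5-bis(benzyloxy)phenyl 4-({2-[4-(benzyloxy)phenyl]-5-hydroxy-7-methoxy-4-oxo-4H-chromen-6-yl}oxy)benzoate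
Product: 17 5,7-bis(benzyloxy)-2-[4-({2-[4-(benzyloxy)phenyl]-5-hydroxy-7-methoxy-4-oxo-4H-chromen-6-yl}oxy)phenyl]-4H-chromen-4-one, via diketone 16 (not isolated)
Conditions: LiN(SiMe3)2 (3.5 equiv), THF, −20 °C to rt; AcOH; then p-TsOH·H2O (cat.), toluene, 80 °C
Reagents that add atoms: none
Why: Baker–Venkataraman rearrangement (the acetyl enolate attacks the neighbouring aryl ester, O-to-C acyl shift, with one extra equivalent of base for the 5-OH) gives the 2-hydroxyaryl 1,3-diketone, and acid-catalysed cyclodehydration then closes the pyranone ring of the apigenin unit, the classical flavone synthesis.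

Step 10
Reactants: 17 5,7-bis(benzyloxy)-2-[4-({2-[4-(benzyloxy)phenyl]-5-hydroxy-7-methoxy-4-oxo-4H-chromen-6-yl}oxy)phenyl]-4H-chromen-4-one
Product: 18 isocryptomerin
Conditions: H2 (1 atm), 10% Pd/C, THF/MeOH, rt
Reagents that add atoms: none
Why: Catalytic hydrogenolysis cleaves the three aryl benzyl ethers to phenols and toluene, while the flavone C2–C3 double bonds, the methyl ether and the diaryl ether are normally retained at atmospheric pressure.

**Compound list**

1 | 1-(benzyloxy)-4-ethynylbenzene | C#Cc1ccc(OCc2ccccc2)cc1 | starting material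
2 | 3-[4-(benzyloxy)phenyl]prop-2-ynoic acid | OC(=O)C#Cc1ccc(OCc2ccccc2)cc1 | intermediate
3 | 3-[4-(benzyloxy)phenyl]prop-2-ynoyl chloride | ClC(=O)C#Cc1ccc(OCc2ccccc2)cc1 | intermediate
4 | methyl acetoacetate | CC(=O)CC(=O)OC | starting material
5 | methyl 2-acetyl-5-[4-(benzyloxy)phenyl]-3-oxopent-4-ynoate | COC(=O)C(C(C)=O)C(=O)C#Cc1ccc(OCc2ccccc2)cc1 | intermediate
6 | methyl 6-[4-(benzyloxy)phenyl]-2-methyl-4-oxo-4H-pyran-3-carboxylate | COC(=O)c1c(C)oc(-c2ccc(OCc3ccccc3)cc2)cc1=O | intermediate
7 | tert-butyl 4-hydroxybenzoate | CC(C)(C)OC(=O)c1ccc(O)cc1 | starting material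
8 | methyl bromoacetate | COC(=O)CBr | starting material
9 | methyl 2-[4-(tert-butoxycarbonyl)phenoxy]acetate | COC(=O)COc1ccc(C(=O)OC(C)(C)C)cc1 | intermediate
10 | methyl 6-[4-(benzyloxy)phenyl]-2-{3-[4-(tert-butoxycarbonyl)phenoxy]-2-oxopropyl}-4-oxo-4H-pyran-3-carboxylate | COC(=O)c1c(CC(=O)COc2ccc(C(=O)OC(C)(C)C)cc2)oc(-c2ccc(OCc3ccccc3)cc2)cc1=O | intermediate
11 | tert-butyl 4-({2-[4-(benzyloxy)phenyl]-5,7-dihydroxy-4-oxo-4H-chromen-6-yl}oxy)benzoate | CC(C)(C)OC(=O)c1ccc(Oc2c(O)cc3oc(-c4ccc(OCc5ccccc5)cc4)cc(=O)c3c2O)cc1 | intermediate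
12 | tert-butyl 4-({2-[4-(benzyloxy)phenyl]-5-hydroxy-7-methoxy-4-oxo-4H-chromen-6-yl}oxy)benzoate | COc1cc2oc(-c3ccc(OCc4ccccc4)cc3)cc(=O)c2c(O)c1Oc1ccc(C(=O)OC(C)(C)C)cc1 | intermediate
13 | 4-({2-[4-(benzyloxy)phenyl]-5-hydroxy-7-methoxy-4-oxo-4H-chromen-6-yl}oxy)benzoic acid | COc1cc2oc(-c3ccc(OCc4ccccc4)cc3)cc(=O)c2c(O)c1Oc1ccc(C(=O)O)cc1 | intermediate
14 | 1-[2,4-bis(benzyloxy)-6-hydroxyphenyl]ethan-1-one | CC(=O)c1c(O)cc(OCc2ccccc2)cc1OCc1ccccc1 | starting material
15 | 2-acetyl-3,5-bis(benzyloxy)phenyl 4-({2-[4-(benzyloxy)phenyl]-5-hydroxy-7-methoxy-4-oxo-4H-chromen-6-yl}oxy)benzoate | COc1cc2oc(-c3ccc(OCc4ccccc4)cc3)cc(=O)c2c(O)c1Oc1ccc(C(=O)Oc2cc(OCc3ccccc3)cc(OCc3ccccc3)c2C(C)=O)cc1 | intermediate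
16 | 1-[2,4-bis(benzyloxy)-6-hydroxyphenyl]-3-[4-({2-[4-(benzyloxy)phenyl]-5-hydroxy-7-methoxy-4-oxo-4H-chromen-6-yl}oxy)phenyl]propane-1,3-dione | COc1cc2oc(-c3ccc(OCc4ccccc4)cc3)cc(=O)c2c(O)c1Oc1ccc(C(=O)CC(=O)c2c(O)cc(OCc3ccccc3)cc2OCc2ccccc2)cc1 | intermediate
17 | 5,7-bis(benzyloxy)-2-[4-({2-[4-(benzyloxy)phenyl]-5-hydroxy-7-methoxy-4-oxo-4H-chromen-6-yl}oxy)phenyl]-4H-chromen-4-one | COc1cc2oc(-c3ccc(OCc4ccccc4)cc3)cc(=O)c2c(O)c1Oc1ccc(-c2cc(=O)c3c(OCc4ccccc4)cc(OCc4ccccc4)cc3o2)cc1 | intermediate
18 | isocryptomerin, 5,7-dihydroxy-2-(4-{[5-hydroxy-2-(4-hydroxyphenyl)-7-methoxy-4-oxo-4H-chromen-6-yl]oxy}phenyl)-4H-chromen-4-one | COc1cc2oc(-c3ccc(O)cc3)cc(=O)c2c(O)c1Oc1ccc(-c2cc(=O)c3c(O)cc(O)cc3o2)cc1 | target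

**Step count**

Total: 10 steps. Longest linear sequence: 9 steps (steps 1, 2, 3, 5, 6, 7, 8, 9, 10); step 4 is the side branch.

**Steps most likely to fail**

1. Step 5 (proposed annulation).
   - What may go wrong: proton transfer from the first-formed ketone or from the aryloxyacetate to the lateral anion may stall the Claisen stage. Ring closure may run through the enolate oxygen and stop at the enol lactone. The amide base may add to the electron-poor pyranone ring.
   - Fallback (known chemistry; sets out from phenol 7 and rejoins the route at 12, so steps 5 and 6 are bypassed): the diaryl ether is made by copper-mediated coupling. Commercial genkwanin (5-hydroxy-2-(4-hydroxyphenyl)-7-methoxy-4H-chromen-4-one) is benzylated at its free 4'-OH with BnBr and K2CO3 in acetone to give 2-[4-(benzyloxy)phenyl]-5-hydroxy-7-methoxy-4H-chromen-4-one F1. Iodination ortho to the free 5-OH with benzyltrimethylammonium dichloroiodate (PhCH2NMe3 ICl2) and CaCO3 in CH2Cl2/MeOH should give 2-[4-(benzyloxy)phenyl]-5-hydroxy-6-iodo-7-methoxy-4H-chromen-4-one F2. Ullmann diaryl ether coupling of F2 with 7 (CuI, picolinic acid, K3PO4, DMSO, 90 °C) should then deliver 12.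

2. Step 8 (esterification beside a free phenol).
   - What may go wrong: the activated acid may be intercepted by the 5-OH of a second molecule of 13 (self-esterification), or may rearrange to the N-acylurea while the hindered, hydrogen-bonded phenol of 14 reacts slowly.
   - Fallback (sets out from 13 and rejoins at diketone 16, which then only needs the acid cyclodehydration of step 9): no activated carboxyl group is generated next to free phenols. The carboxylate of 13 is alkylated with MeI and KHCO3 in DMF to methyl 4-({2-[4-(benzyloxy)phenyl]-5-hydroxy-7-methoxy-4-oxo-4H-chromen-6-yl}oxy)benzoate F3. The lithium dianion of acetophenone 14 (LiN(SiMe3)2, THF, −78 °C to rt, one further equivalent for the 5-OH of F3) is then condensed with F3 in a crossed Claisen condensation to give 16 directly.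

3. Step 3 (acylation and pyranone closure).
   - What may go wrong: chloride or pyridine may add to the conjugated triple bond of the ynoyl chloride, the enolate may be acylated on oxygen, or the acylation may be slow enough for the acid chloride to decompose.
   - Fallback (sets out from acid 2 and rejoins at tricarbonyl compound 5, closed to 6 with DMAP as in step 3; acid chloride 3 is bypassed): the two acyl groups are introduced in the reverse order. Acid 2 and carbonyldiimidazole in THF give 3-[4-(benzyloxy)phenyl]-1-(1H-imidazol-1-yl)prop-2-yn-1-one F4. Decarboxylative Claisen condensation of F4 with potassium methyl malonate, MgCl2 and Et3N gives methyl 5-[4-(benzyloxy)phenyl]-3-oxopent-4-ynoate F5. C-acetylation of the magnesium chelate of F5 with acetyl chloride (MgCl2, pyridine, CH2Cl2) then gives 5.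

**Further compounds**

F1 | step 5 | 2-[4-(benzyloxy)phenyl]-5-hydroxy-7-methoxy-4H-chromen-4-one | COc1cc(O)c2c(c1)oc(-c1ccc(OCc3ccccc3)cc1)cc2=O
F2 | step 5 | 2-[4-(benzyloxy)phenyl]-5-hydroxy-6-iodo-7-methoxy-4H-chromen-4-one | COc1cc2oc(-c3ccc(OCc4ccccc4)cc3)cc(=O)c2c(O)c1I
F3 | step 8 | methyl 4-({2-[4-(benzyloxy)phenyl]-5-hydroxy-7-methoxy-4-oxo-4H-chromen-6-yl}oxy)benzoate | COC(=O)c1ccc(Oc2c(OC)cc3oc(-c4ccc(OCc5ccccc5)cc4)cc(=O)c3c2O)cc1
F4 | step 3 | 3-[4-(benzyloxy)phenyl]-1-(1H-imidazol-1-yl)prop-2-yn-1-one | O=C(C#Cc1ccc(OCc2ccccc2)cc1)n1ccnc1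
F5 | step 3 | methyl 5-[4-(benzyloxy)phenyl]-3-oxopent-4-ynoate | COC(=O)CC(=O)C#Cc1ccc(OCc2ccccc2)cc1
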